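**Retrosynthetic overview**

1. The oxirane is removed first (hydroxyl-directed epoxidation of C4=C5 by the C6 hydroxyl). The C6 carbinol then goes back to an enone, the aryl ester to the C8 alcohol, and the C8 carbinol with C7 to a ten-membered 2-isopropyl-1,3-dione (enantioselective reduction with dynamic resolution of C7).
2. Key disconnection: the 1,3-dione is the ring-merged retro-aldol product of a 1-siloxybicyclo[6.2.0]decadienone. That is the [2+2] adduct of chloro(isopropyl)ketene with the C6=C9 silyl enol ether of (2Z,6Z)-3,7-dimethylcycloocta-2,6-dienone.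
3. Feature the strategy rests on: C7 (isopropyl) and C8 (ester) are a two-carbon unit inserted between C6 and C9 of a cis,cis-dimethylcyclooctadiene ring (C9, C10, C1, C2, C3, C4, C5, C6). The small ring fixes both trisubstituted olefins (C10=C1 and C4=C5) as cis.
4. The dienone (one conjugated and one β,γ olefin) comes from (1Z,5Z)-1,5-dimethylcycloocta-1,5-diene by monoepoxidation, selenide opening with selenoxide elimination, and oxidative allylic transposition. This sequence places the carbonyl at C6 without a regiochemical choice.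
5. Ring order: eight-membered ring (purchased), four-membered ring fused at C6–C9 (step 6), ten-membered ring by scission of that shared bond (step 8), oxirane (step 12).

Key step: step 8

Remark: ring carbons carry the labels of the target throughout: C1 (olefinic CH), C2, C3, C4 (methyl-bearing), C5, C6, C7 (isopropyl-bearing), C8, C9, C10 (methyl-bearing).
Remark: the commercial dimethylcyclooctadiene is taken as free of its 1,6-dimethyl isomer (fractional distillation, or chromatography at the epoxide stage).
Remark: the enantiomer of the ruthenium catalyst that gives C8 (R) is used in step 9.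

**Route**

Step 1
Reactants: 1 (1Z,5Z)-1,5-dimethylcycloocta-1,5-diene
Product: 2 (Z)-1,5-dimethyl-9-oxabicyclo[6.1.0]non-4-ene (cis-fused C4–C5 monoepoxide; racemic)
Conditions: mCPBA (0.95 equiv), CH2Cl2, −20 → 0 °C; aq. Na2SO3/NaHCO3 wash
Reagents that add atoms: 3-chloroperbenzoic acid (mCPBA), OOC(=O)c1cccc(Cl)c1
Why: Prilezhaev epoxidation; the two olefins of the C2-symmetric diene are equivalent, so a slight deficit of peracid should give mainly the monoepoxide, and concerted syn oxygen transfer to the cis olefin gives the cis-fused oxirane (racemic; both centres are erased by step 3).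

Step 2
Reactants: 2 (Z)-1,5-dimethyl-9-oxabicyclo[6.1.0]non-4-ene
Product: 5 (2Z,5Z)-1,5-dimethylcycloocta-2,5-dien-1-ol (racemic), via trans-hydroxy selenide 3 (not isolated), via selenoxide 4 (not isolated)
Conditions: PhSeSePh (0.55 equiv), NaBH4, EtOH, reflux; then THF, 30% H2O2, pyridine, 0 °C → rt
Reagents that add atoms: none
Why: Epoxide opening by selenide followed by selenoxide syn-elimination (organoselenium epoxide-to-allylic-alcohol transposition): the selenide attacks the less substituted C5 with inversion, and the selenoxide can only eliminate towards C6 because C4 has no hydrogen, which gives the tertiary allylic alcohol with a ring-enforced cis C5=C6 olefin.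

Step 3
Reactants: 5 (2Z,5Z)-1,5-dimethylcycloocta-2,5-dien-1-ol
Product: 6 (2Z,6Z)-3,7-dimethylcycloocta-2,6-dien-1-one
Conditions: pyridinium chlorochromate (2 equiv), 4 Å molecular sieves, CH2Cl2, rt
Reagents that add atoms: pyridinium chlorochromate, [O-][Cr](=O)(=O)Cl.c1cc[nH+]cc1 (its oxygen becomes the carbonyl oxygen; the hydroxyl oxygen of 5 is lost)
Why: Babler–Dauben oxidative transposition: the tertiary allylic alcohol cannot be oxidised in place, so oxygen is transposed [3,3] to C6 and oxidised there, which puts the carbonyl next to the olefinic CH and restores the cis C4=C5 olefin, a regiochemistry that direct allylic oxidation of 1 would not secure.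

Step 4
Reactants: 6 (2Z,6Z)-3,7-dimethylcycloocta-2,6-dien-1-one
Product: 8 3,7-dimethyl-1-(trimethylsilyloxy)cycloocta-1,3,7-triene (all three olefins cis within the ring), via lithium dienolate 7 (not isolated)
Conditions: LiN(iPr)2 (1.1 equiv), THF, −78 °C; Me3SiCl, Et3N, −78 → 0 °C; pentane, filtration, used at once
Reagents that add atoms: chlorotrimethylsilane, C[Si](C)(C)Cl
Why: Kinetic enolate formation and O-silylation: the amide base at −78 °C removes a C9 proton, which is α′ to the carbonyl and allylic to C10=C1, in preference to a γ proton of the enone, and trapping on oxygen gives the C6=C9 silyl enol ether, which is kept cold to avoid electrocyclisation of the cyclooctatriene.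

Step 5
Reactants: 9 3-methylbutanoyl chloride
Product: 10 2-chloro-3-methylbutanoyl chloride (racemic)
Conditions: N-chlorosuccinimide, SOCl2 (solvent), conc. HCl (cat.), 80 °C; distillation
Reagents that add atoms: N-chlorosuccinimide, O=C1CCC(=O)N1Cl
Why: Acid-catalysed α-chlorination of an acid chloride through its enol (Hell–Volhard–Zelinsky-type halogenation), with thionyl chloride as solvent keeping the acyl chloride intact; the new centre is racemic and disappears in the ketene.

Step 6
Reactants: 8 3,7-dimethyl-1-(trimethylsilyloxy)cycloocta-1,3,7-triene; 10 2-chloro-3-methylbutanoyl chloride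
Product: 12 (2Z,6Z)-10-chloro-3,7-dimethyl-10-(propan-2-yl)-1-(trimethylsilyloxy)bicyclo[6.2.0]deca-2,6-dien-9-one (racemic; cis ring fusion; C7 epimers), via chloro(isopropyl)ketene 11 (not isolated)
Conditions: 10 (1.5 equiv), Et3N (1.5 equiv, slow addition), hexane, 0 → 25 °C
Reagents that add atoms: none
Why: Ketene–enol ether [2+2] cycloaddition: dehydrochlorination of 10 gives the electrophilic chloro(alkyl)ketene, whose carbonyl carbon (C8) bonds to the nucleophilic β-carbon C9 of the silyl enol ether and whose substituted carbon (C7) bonds to the siloxy carbon C6, suprafacially on the cis enol ether so that the four-membered ring is cis-fused; C7 forms as a mixture, which does not matter.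

Step 7
Reactants: 12 (2Z,6Z)-10-chloro-3,7-dimethyl-10-(propan-2-yl)-1-(trimethylsilyloxy)bicyclo[6.2.0]deca-2,6-dien-9-one
Product: 13 (2Z,6Z)-3,7-dimethyl-10-(propan-2-yl)-1-(trimethylsilyloxy)bicyclo[6.2.0]deca-2,6-dien-9-one (racemic; cis ring fusion; C7 epimers)
Conditions: Zn dust, AcOH, 2-propanol/H2O, 0 °C → rt
Reagents that add atoms: none
Why: Reductive dehalogenation of an α-chloro ketone by zinc, the zinc enolate being protonated by acetic acid faster than it can expel the β-siloxy group; the C7 configuration is again irrelevant, and early loss of silicon would only lead on to 15.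

Step 8
Reactants: 13 (2Z,6Z)-3,7-dimethyl-10-(propan-2-yl)-1-(trimethylsilyloxy)bicyclo[6.2.0]deca-2,6-dien-9-one
Product: 15 (4Z,8Z)-5,9-dimethyl-2-(propan-2-yl)cyclodeca-4,8-diene-1,3-dione (C7 epimerisable), via tetrabutylammonium cyclobutanolate 14 (not isolated)
Conditions: Bu4NF (1.05 equiv), THF, −78 → 0 °C; AcOH quench
Reagents that add atoms: none
Why: Fluoride removes the bridgehead trimethylsilyl group, and the C6 alkoxide 14, which is β to the cyclobutanone carbonyl, undergoes retro-aldol scission of the C6–C9 bond shared by the four- and eight-membered rings, so that C6 becomes the enone carbonyl and C8–C9 an enolate that is protonated at C9. The closest known reaction type is the two-carbon ring expansion of cyclic silyl enol ethers through ketene [2+2] adducts, in which 1-siloxybicyclo[n.2.0]alkanones open to cycloalkane-1,3-diones. The ten-membered ring is not closed end to end but arises by merging the two fused rings when their common bond breaks. No stereocentre is created: C6 and C9 lose theirs and C7 stays epimerisable, while the two cis olefins are not touched and keep the geometry fixed in the eight-membered ring. The step needs cleavage of C6–C9 and not of C6–C7, nor an oxyanion-accelerated Cope shift of the divinylcyclobutanolate; this should be secured because only C6–C9 scission gives an enolate conjugated with the C10=C1 olefin and releases the bicyclic strain, whereas the Cope shift would only exchange one four-membered ring for another. Proton transfer then gives the C7 β-diketonate, which keeps the charge away from C9 and so protects the β,γ-olefin from moving into conjugation before the quench.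

Step 9
Reactants: 15 (4Z,8Z)-5,9-dimethyl-2-(propan-2-yl)cyclodeca-4,8-diene-1,3-dione
Product: 16 (2Z,6Z,9R,10R)-9-hydroxy-3,7-dimethyl-10-(propan-2-yl)cyclodeca-2,6-dien-1-one
Conditions: RuCl(p-cymene)[threo-TsNCH(Ph)CH(Ph)NH2] (2 mol %; enantiomer chosen for the C8 configuration of 16), HCO2H/Et3N (5:2), CH2Cl2, 30 °C
Reagents that add atoms: none
Why: Noyori–Ikariya asymmetric transfer hydrogenation with dynamic kinetic resolution: C7 epimerises through the enol of the β-diketone under Et3N, the ruthenium hydride reduces the more electrophilic non-conjugated C8 carbonyl, hydride enters anti to the isopropyl group (hydroxyl cis to isopropyl) and the ligand selects the enantiomer, which sets C8 (R) and C7 (descriptor R here, S in the target for the same arrangement in space).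

Step 10
Reactants: 16 (2Z,6Z,9R,10R)-9-hydroxy-3,7-dimethyl-10-(propan-2-yl)cyclodeca-2,6-dien-1-one; 17 3,4,5-trimethoxybenzoyl chloride
Product: 18 (1R,3Z,7Z,10R)-3,7-dimethyl-9-oxo-10-(propan-2-yl)cyclodeca-3,7-dien-1-yl 3,4,5-trimethoxybenzoate
Conditions: 17 (1.3 equiv), pyridine, 4-(dimethylamino)pyridine (0.1 equiv), CH2Cl2, 0 °C
Reagents that add atoms: none
Why: Nucleophile-catalysed acylation of the only hydroxyl group; the weak base and low temperature should avoid β-elimination of the new acyloxy group and epimerisation at C7, and no stereocentre is touched.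

Step 11
Reactants: 18 (1R,3Z,7Z,10R)-3,7-dimethyl-9-oxo-10-(propan-2-yl)cyclodeca-3,7-dien-1-yl 3,4,5-trimethoxybenzoate
Product: 19 (1R,3Z,7Z,9S,10S)-9-hydroxy-3,7-dimethyl-10-(propan-2-yl)cyclodeca-3,7-dien-1-yl 3,4,5-trimethoxybenzoate
Conditions: NaBH4, CeCl3·7H2O, MeOH/THF, −78 °C
Reagents that add atoms: none
Why: Luche 1,2-reduction of the enone: in the Felkin–Anh sense hydride should attack C6 from the periphery of the ring, anti to the C7–C8 bond and past the C7 hydrogen rather than the isopropyl group, which places the new hydroxyl cis to the isopropyl group and to the ester (C6, descriptor S here and R in the target for the same arrangement), while the aryl ester is inert to borohydride at this temperature.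

Step 12
Reactants: 19 (1R,3Z,7Z,9S,10S)-9-hydroxy-3,7-dimethyl-10-(propan-2-yl)cyclodeca-3,7-dien-1-yl 3,4,5-trimethoxybenzoate
Product: 20 (1R,2R,3S,4R,6Z,10S)-2-hydroxy-6,10-dimethyl-3-(propan-2-yl)-11-oxabicyclo[8.1.0]undec-6-en-4-yl 3,4,5-trimethoxybenzoate (CNP0260213.10)
Conditions: VO(acac)2 (5 mol %), t-BuOOH (1.5 equiv, in decane), CH2Cl2, 0 °C → rt
Reagents that add atoms: tert-butyl hydroperoxide, CC(C)(C)OO
Why: Hydroxyl-directed epoxidation: the vanadium alkoxide of the C6 hydroxyl should deliver the peroxide oxygen to the allylic C4=C5 olefin on the face syn to that hydroxyl through a small O–C6–C5=C4 dihedral angle, as in medium-ring cycloalkenols, which gives the cis epoxy alcohol with C4 (S) and C5 (R), while the C10=C1 olefin, which has no free hydroxyl near it, is left alone.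

**Compound list**

1 | (1Z,5Z)-1,5-dimethylcycloocta-1,5-diene | C1/C(C)=C\CC/C(C)=C\C1 | starting material
2 | (Z)-1,5-dimethyl-9-oxabicyclo[6.1.0]non-4-ene, cis-fused, racemic (one enantiomer drawn) | C1/C(C)=C\CC[C@]2(C)O[C@@H]2C1 | intermediate
3 | trans-(Z)-1,5-dimethyl-8-(phenylselanyl)cyclooct-4-en-1-ol, racemic, not isolated | C1/C(C)=C\CC[C@](C)(O)[C@@H]([Se]c2ccccc2)C1 | intermediate
4 | trans-(Z)-1,5-dimethyl-8-(phenylseleninyl)cyclooct-4-en-1-ol, racemic, not isolated | C1/C(C)=C\CC[C@](C)(O)[C@@H]([Se](=O)c2ccccc2)C1 | intermediate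
5 | (2Z,5Z)-1,5-dimethylcycloocta-2,5-dien-1-ol, racemic (one enantiomer drawn) | C[C@@]1(O)/C=C\C/C(C)=C\CC1 | intermediate
6 | (2Z,6Z)-3,7-dimethylcycloocta-2,6-dien-1-one | C1/C(C)=C\C(=O)C/C(C)=C\C1 | intermediate
7 | lithium 3,7-dimethylcycloocta-1,3,7-trien-1-olate (ring-cis olefins), not isolated | C1/C(C)=C\C(O[Li])=C/C(C)=C\C1 | intermediate
8 | 3,7-dimethyl-1-(trimethylsilyloxy)cycloocta-1,3,7-triene (ring-cis olefins) | C1/C(C)=C\C(O[Si](C)(C)C)=C/C(C)=C\C1 | intermediate
9 | 3-methylbutanoyl chloride | CC(C)CC(Cl)=O | starting material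
10 | 2-chloro-3-methylbutanoyl chloride, racemic | CC(C)C(Cl)C(Cl)=O | intermediate
11 | 2-chloro-3-methylbut-1-en-1-one (chloro(isopropyl)ketene), not isolated | CC(C)C(Cl)=C=O | intermediate
12 | (2Z,6Z)-10-chloro-3,7-dimethyl-10-(propan-2-yl)-1-(trimethylsilyloxy)bicyclo[6.2.0]deca-2,6-dien-9-one, cis-fused, racemic, C7 epimers | CC(C)C1(Cl)C(=O)[C@@H]2/C(C)=C\CC/C(C)=C\[C@]12O[Si](C)(C)C | intermediate
13 | (2Z,6Z)-3,7-dimethyl-10-(propan-2-yl)-1-(trimethylsilyloxy)bicyclo[6.2.0]deca-2,6-dien-9-one, cis-fused, racemic, C7 epimers (key-step precursor) | CC(C)C1C(=O)[C@@H]2/C(C)=C\CC/C(C)=C\[C@]12O[Si](C)(C)C | intermediate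
14 | tetrabutylammonium (2Z,6Z)-3,7-dimethyl-9-oxo-10-(propan-2-yl)bicyclo[6.2.0]deca-2,6-dien-1-olate, not isolated | CC(C)C1C(=O)[C@@H]2/C(C)=C\CC/C(C)=C\[C@]12[O-].CCCC[N+](CCCC)(CCCC)CCCC | intermediate
15 | (4Z,8Z)-5,9-dimethyl-2-(propan-2-yl)cyclodeca-4,8-diene-1,3-dione, C7 labile (key-step product) | CC(C)C1C(=O)C/C(C)=C\CC/C(C)=C\C1=O | intermediate
16 | (2Z,6Z,9R,10R)-9-hydroxy-3,7-dimethyl-10-(propan-2-yl)cyclodeca-2,6-dien-1-one | O[C@@H]1C/C(C)=C\CC/C(C)=C\C(=O)[C@@H]1C(C)C | intermediate
17 | 3,4,5-trimethoxybenzoyl chloride | COc1cc(C(Cl)=O)cc(OC)c1OC | starting material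
18 | (1R,3Z,7Z,10R)-3,7-dimethyl-9-oxo-10-(propan-2-yl)cyclodeca-3,7-dien-1-yl 3,4,5-trimethoxybenzoate | COc1cc(C(=O)O[C@@H]2C/C(C)=C\CC/C(C)=C\C(=O)[C@@H]2C(C)C)cc(OC)c1OC | intermediate
19 | (1R,3Z,7Z,9S,10S)-9-hydroxy-3,7-dimethyl-10-(propan-2-yl)cyclodeca-3,7-dien-1-yl 3,4,5-trimethoxybenzoate | COc1cc(C(=O)O[C@@H]2C/C(C)=C\CC/C(C)=C\[C@H](O)[C@@H]2C(C)C)cc(OC)c1OC | intermediate
20 | (1R,2R,3S,4R,6Z,10S)-2-hydroxy-6,10-dimethyl-3-(propan-2-yl)-11-oxabicyclo[8.1.0]undec-6-en-4-yl 3,4,5-trimethoxybenzoate (ring labels: 4S,5R,6R,7S,8R) | COc1cc(C(=O)O[C@@H]2C/C(C)=C\CC[C@]3(C)O[C@@H]3[C@H](O)[C@@H]2C(C)C)cc(OC)c1OC | target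

**Step count**

Total: 12 steps. Longest linear sequence: 11 steps (steps 1–4 and 6–12); step 5 is a one-step branch.

**Steps most likely to fail**

1. Step 9. The catalyst has no aryl or alkynyl group to recognise at C8, so hydride transfer may be slow, may go to the C6 enone carbonyl instead, or may discriminate poorly between the two enantiomers of the dione; a largely enolised dione would not be reduced at all. Fallback, from 15 and back at 16: reduction without a chiral catalyst (NaBH4, MeOH/CH2Cl2, −78 °C; saturated C8 carbonyl before the enone, hydride anti to the isopropyl group) should give the racemic cis-hydroxy ketone F6. This is resolved by preparative chromatography on a chiral stationary phase (amylose tris(3,5-dimethylphenylcarbamate)), which gives 16. The antipode ent-16 F7 is oxidised back to 15 (Dess–Martin periodinane, 1,1,1-triacetoxy-1,1-dihydro-1,2-benziodoxol-3(1H)-one) and recycled, since C7 of 15 racemises.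

2. Step 6. The hindered chloro(isopropyl)ketene may dimerise faster than it adds to the fully substituted C6 terminus of the enol ether, may add at one of the flanking olefins or across the siloxydiene in a [4+2] sense, and the amine hydrochloride may desilylate the enol ether. Fallback, from 8 and back at 15: the two ring carbons are brought in without the isopropyl group by the least hindered and most reactive ketene. Dichloroketene F1 (Cl2CHCOCl, Et3N, hexane, 0 °C) should add to 8 to give the 10,10-dichloro-1-siloxybicyclo[6.2.0]decadienone F2. Zn/AcOH removes both chlorines to give the siloxycyclobutanone F3, and Bu4NF as in step 8 opens it to (4Z,8Z)-5,9-dimethylcyclodeca-4,8-diene-1,3-dione F4. Knoevenagel condensation with acetone (TiCl4, pyridine, THF, 0 °C) gives the 2-isopropylidene dione F5. Conjugate reduction of its doubly activated olefin with diethyl 2,6-dimethyl-1,4-dihydropyridine-3,5-dicarboxylate (Hantzsch ester) gives 15.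

3. Step 11. Several ring conformers of the ten-membered enone may react, giving poor facial selectivity at C6; 1,3-migration of the aroyl group to the new hydroxyl is a second possible loss. Fallback, from 18 and back at 19: reagent control in place of substrate control by Corey–Bakshi–Shibata reduction with 1-methyl-3,3-diphenyltetrahydro-1H,3H-pyrrolo[1,2-c][1,3,2]oxazaborole and catecholborane in toluene at −78 °C. The catalyst is used as the enantiomer that delivers the C6 configuration drawn for 19. This fallback makes no new compound (F0).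

**Further compounds**

F1 | step 6 | dichloroketene | ClC(Cl)=C=O
F2 | step 6 | (2Z,6Z)-10,10-dichloro-3,7-dimethyl-1-(trimethylsilyloxy)bicyclo[6.2.0]deca-2,6-dien-9-one, cis-fused, racemic | ClC1(Cl)C(=O)[C@@H]2/C(C)=C\CC/C(C)=C\[C@]12O[Si](C)(C)C
F3 | step 6 | (2Z,6Z)-3,7-dimethyl-1-(trimethylsilyloxy)bicyclo[6.2.0]deca-2,6-dien-9-one, cis-fused, racemic | C1C(=O)[C@@H]2/C(C)=C\CC/C(C)=C\[C@]12O[Si](C)(C)C
F4 | step 6 | (4Z,8Z)-5,9-dimethylcyclodeca-4,8-diene-1,3-dione | C1C(=O)C/C(C)=C\CC/C(C)=C\C1=O
F5 | step 6 | (4Z,8Z)-5,9-dimethyl-2-(propan-2-ylidene)cyclodeca-4,8-diene-1,3-dione | CC(C)=C1C(=O)C/C(C)=C\CC/C(C)=C\C1=O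
F6 | step 9 | racemic cis-(2Z,6Z)-9-hydroxy-3,7-dimethyl-10-(propan-2-yl)cyclodeca-2,6-dien-1-one (both enantiomers) | O[C@@H]1C/C(C)=C\CC/C(C)=C\C(=O)[C@@H]1C(C)C.O[C@H]1C/C(C)=C\CC/C(C)=C\C(=O)[C@H]1C(C)C
F7 | step 9 | (2Z,6Z,9S,10S)-9-hydroxy-3,7-dimethyl-10-(propan-2-yl)cyclodeca-2,6-dien-1-one (ent-16) | O[C@H]1C/C(C)=C\CC/C(C)=C\C(=O)[C@H]1C(C)C
F0 | step 11 | none | none
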